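**Retrosynthetic overview**

1. Last step is O–Si cleavage. The only ring, the butenolide, is not built in the route: it enters intact as 3-bromofuran-2(5H)-one (from furan-2(5H)-one) and is attached last by a Pd-catalysed B-alkyl Suzuki coupling.
2. C2–C3 bond and the C2 stereocentre (target numbered as an undec-9-en-1-yl acetate; C2 carries the butenolide arm, C6 is the second stereocentre): Ni-catalysed stereoconvergent alkyl–alkyl Suzuki coupling of a C13 alkylborane with racemic 2-bromopent-4-enyl acetate, acetate-directed (new).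
3. C6–C7 bond and the C6 stereocentre: the same coupling type in its established carbamate-directed form, between a homoallylic borane from a (Z)-dienyl silyl ether and racemic 2-bromopent-4-enyl carbamate; the carbamate is then exchanged for acetate.
4. (Z)-Trisubstituted olefin: Cu-catalysed anti-carbomagnesiation/iodination of propargyl alcohol, then Pd-catalysed vinylation.
5. Three branches are made in parallel (Z-diene; racemic bromides from methyl pent-4-enoate; bromobutenolide) and joined by three cross-couplings.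

Assumption: each of the two nickel couplings takes whichever diamine ligand enantiomer delivers the drawn configuration, with the sense of induction to be settled on the first run (the two couplings need opposite ligand enantiomers); the bromides derived from methyl pent-4-enoate are used as racemates.

**Route**

Step 1
Reactants: 1 prop-2-yn-1-ol
Product: 3 (Z)-3-iodo-2-methylprop-2-en-1-ol, via alkenylmagnesium alkoxide 2 (not isolated)
Conditions: MeMgBr (2.5 equiv), CuI (10 mol %), THF, −10 °C to rt; then I2, −10 °C to rt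
Reagents that add atoms: methylmagnesium bromide C[Mg]Br; iodine II
Why: Copper-catalysed anti-carbomagnesiation of the propargylic alkoxide (Duboudin-type) puts magnesium cis to CH2O in a five-membered chelate, and iodinolysis with retention gives the Z iodide.

Step 2
Reactants: 3 (Z)-3-iodo-2-methylprop-2-en-1-ol
Product: 4 tert-butyl{[(2Z)-3-iodo-2-methylprop-2-en-1-yl]oxy}dimethylsilane
Conditions: TBSCl, imidazole, CH2Cl2, 0 °C to rt
Reagents that add atoms: tert-butyldimethylsilyl chloride CC(C)(C)[Si](C)(C)Cl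
Why: Standard imidazole-mediated silylation of a primary alcohol.

Step 3
Reactants: 4 tert-butyl{[(2Z)-3-iodo-2-methylprop-2-en-1-yl]oxy}dimethylsilane
Product: 5 tert-butyl(dimethyl){[(2Z)-2-methylpenta-2,4-dien-1-yl]oxy}silane
Conditions: CH2=CHMgBr (1.3 equiv), Pd(PPh3)4 (3 mol %), THF, 0 °C to rt
Reagents that add atoms: vinylmagnesium bromide C=C[Mg]Br
Why: Palladium-catalysed Kumada–Corriu coupling of an alkenyl iodide, which proceeds with retention of the Z geometry.

Step 4
Reactants: 6 methyl pent-4-enoate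
Product: 8 methyl 2-bromopent-4-enoate (racemic), via lithium ester enolate 7 (not isolated)
Conditions: LiN(i-Pr)2, THF, −78 °C; then CBr4 (inverse addition), −78 °C; AcOH quench
Reagents that add atoms: carbon tetrabromide BrC(Br)(Br)Br
Why: Electrophilic α-bromination of an ester enolate, which is far more nucleophilic than the terminal alkene; the new centre is racemic, as wanted.

Step 5
Reactants: 8 methyl 2-bromopent-4-enoate (racemic)
Product: 9 2-bromopent-4-en-1-ol (racemic)
Conditions: i-Bu2AlH (2.2 equiv), CH2Cl2, −78 to −20 °C; aqueous potassium sodium tartrate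
Reagents that add atoms: none
Why: Aluminium hydride reduction of the ester to the primary alcohol at low temperature leaves the secondary C–Br bond and the terminal alkene untouched.

Step 6
Reactants: 9 2-bromopent-4-en-1-ol (racemic)
Product: 10 2-bromopent-4-en-1-yl benzyl(phenyl)carbamate (racemic)
Conditions: BnN(Ph)COCl, pyridine, DMAP (cat.), CH2Cl2, 40 °C
Reagents that add atoms: N-benzyl-N-phenylcarbamoyl chloride O=C(Cl)N(Cc1ccccc1)c1ccccc1
Why: O-Carbamoylation (nucleophilic acyl substitution) under weakly basic conditions, which avoid epoxide formation from the bromohydrin, installs the directing group.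

Step 7
Reactants: 9 2-bromopent-4-en-1-ol (racemic)
Product: 11 2-bromopent-4-en-1-yl acetate (racemic)
Conditions: Ac2O, pyridine, DMAP (cat.), CH2Cl2, 0 °C to rt
Reagents that add atoms: acetic anhydride CC(=O)OC(C)=O
Why: DMAP-catalysed acetylation (acyl transfer) of the primary alcohol under conditions that do not close the epoxide.

Step 8
Reactants: 5 tert-butyl(dimethyl){[(2Z)-2-methylpenta-2,4-dien-1-yl]oxy}silane; 10 2-bromopent-4-en-1-yl benzyl(phenyl)carbamate (racemic)
Product: 13 (2S,5Z)-7-{[tert-butyl(dimethyl)silyl]oxy}-6-methyl-2-(prop-2-en-1-yl)hept-5-en-1-yl benzyl(phenyl)carbamate, via homoallylic 9-BBN borane 12 (not isolated)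
Conditions: 5 (1.6 equiv), 9-BBN-H (1.5 equiv), THF, rt; then 10, NiBr2·diglyme (10 mol %), C2-symmetric N,N′-dimethyl-1,2-diphenylethane-1,2-diamine (12 mol %, enantiomer giving the 2S product), KOt-Bu, i-BuOH, i-Pr2O, rt
Reagents that add atoms: none
Why: Carbamate-directed nickel/chiral-diamine stereoconvergent alkyl–alkyl Suzuki–Miyaura coupling: 9-BBN-H adds anti-Markovnikov to the terminal CH=CH2 of the diene only, and the planar secondary radical formed from either enantiomer of 10 is captured by the carbamate-chelated chiral nickel centre, setting C2 as S (C6 of the target).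

Step 9
Reactants: 13 (2S,5Z)-7-{[tert-butyl(dimethyl)silyl]oxy}-6-methyl-2-(prop-2-en-1-yl)hept-5-en-1-yl benzyl(phenyl)carbamate
Product: 14 (2S,5Z)-7-{[tert-butyl(dimethyl)silyl]oxy}-6-methyl-2-(prop-2-en-1-yl)hept-5-en-1-ol
Conditions: LiAlH4, THF, 0 °C to rt
Reagents that add atoms: none
Why: Hydride cleavage of the carbamate (LiAlH4 reduction) frees the primary alcohol without touching the silyl ether, the alkenes or the stereocentre.

Step 10
Reactants: 14 (2S,5Z)-7-{[tert-butyl(dimethyl)silyl]oxy}-6-methyl-2-(prop-2-en-1-yl)hept-5-en-1-ol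
Product: 15 (2S,5Z)-7-{[tert-butyl(dimethyl)silyl]oxy}-6-methyl-2-(prop-2-en-1-yl)hept-5-en-1-yl acetate
Conditions: Ac2O, pyridine, DMAP (cat.), CH2Cl2, 0 °C to rt
Reagents that add atoms: acetic anhydride CC(=O)OC(C)=O
Why: Standard DMAP-catalysed acetylation (acyl transfer); the stereocentre is not involved.

Step 11
Reactants: 15 (2S,5Z)-7-{[tert-butyl(dimethyl)silyl]oxy}-6-methyl-2-(prop-2-en-1-yl)hept-5-en-1-yl acetate; 11 2-bromopent-4-en-1-yl acetate (racemic)
Product: 17 (2R,6R,9Z)-6-[(acetyloxy)methyl]-11-{[tert-butyl(dimethyl)silyl]oxy}-10-methyl-2-(prop-2-en-1-yl)undec-9-en-1-yl acetate, via primary 9-BBN borane 16 (not isolated)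
Conditions: 15, 9-BBN-H (1.0 equiv), THF, rt; then KOt-Bu (0.95 equiv per boron), i-BuOH, 11 (1.5 equiv), NiBr2·diglyme (10 mol %), C2-symmetric N,N′-dimethyl-1,2-diphenylethane-1,2-diamine (12 mol %, enantiomer giving the 2R product), i-Pr2O, 5 °C to rt
Reagents that add atoms: none
Why: Proposed new method: a nickel/chiral 1,2-diamine stereoconvergent alkyl–alkyl Suzuki coupling in which a plain acetate, not the N,N-disubstituted carbamate for which such couplings of racemic β-bromo alcohol derivatives are established, is the directing group. The monovalent alkylnickel species formed by transmetalation from the alkoxide-activated borane abstracts bromine from either enantiomer of 11 to give a planar secondary radical; the acetate carbonyl can bind nickel in a six-membered chelate, so the chiral diamine tells CH2OAc from allyl during radical capture and reductive elimination from trivalent nickel, giving C2 as R from both enantiomers while the remote C6 centre is untouched; pre-forming the borate with a slight deficit of alkoxide keeps free alkoxide away from the acetates. Closest known reaction: the carbamate-directed nickel-catalysed stereoconvergent Suzuki coupling of racemic acylated bromohydrins with alkyl-9-BBN reagents used in step 8.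

Step 12
Reactants: 18 furan-2(5H)-one
Product: 20 3-bromofuran-2(5H)-one, via trans dibromolactone 19 (not isolated)
Conditions: Br2, CH2Cl2, 0 °C to rt; then Et3N, 0 °C
Reagents that add atoms: bromine BrBr
Why: Anti addition of bromine to the enoate C=C followed by base-induced loss of HBr through the acidic α-hydrogen (bromination–dehydrobromination) gives the α-bromobutenolide.

Step 13
Reactants: 17 (2R,6R,9Z)-6-[(acetyloxy)methyl]-11-{[tert-butyl(dimethyl)silyl]oxy}-10-methyl-2-(prop-2-en-1-yl)undec-9-en-1-yl acetate; 20 3-bromofuran-2(5H)-one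
Product: 22 (2R,6R,9Z)-6-[(acetyloxy)methyl]-11-{[tert-butyl(dimethyl)silyl]oxy}-10-methyl-2-[3-(2-oxo-2,5-dihydrofuran-3-yl)propyl]undec-9-en-1-yl acetate, via primary 9-BBN borane 21 (not isolated)
Conditions: 17, 9-BBN-H (1.1 equiv), THF, rt; then 20 (1.5 equiv), PdCl2(dppf) (5 mol %), AsPh3 (10 mol %), Cs2CO3, DMF/THF/H2O, rt
Reagents that add atoms: none
Why: B-alkyl Suzuki–Miyaura coupling: 9-BBN-H selects the terminal alkene over the trisubstituted one, and the α-bromoenoate adds quickly to zerovalent palladium, so the coupling runs at room temperature where the acetates, the silyl ether and the butenolide survive; no stereocentre is touched.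

Step 14
Reactants: 22 (2R,6R,9Z)-6-[(acetyloxy)methyl]-11-{[tert-butyl(dimethyl)silyl]oxy}-10-methyl-2-[3-(2-oxo-2,5-dihydrofuran-3-yl)propyl]undec-9-en-1-yl acetate
Product: 23 (2R,6R,9Z)-6-[(acetyloxy)methyl]-11-hydroxy-10-methyl-2-[3-(2-oxo-2,5-dihydrofuran-3-yl)propyl]undec-9-en-1-yl acetate (CNP0139404.2)
Conditions: HF·pyridine, pyridine/THF, 0 °C to rt
Reagents that add atoms: none
Why: Buffered fluoride desilylation cleaves only the primary allylic silyl ether and leaves both acetates, the butenolide and the Z olefin intact.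

**Compound list**

1 | prop-2-yn-1-ol | C#CCO | starting material
2 | bromomagnesium (Z)-3-(bromomagnesio)-2-methylprop-2-en-1-olate | Br[Mg]/C=C(/C)CO[Mg]Br | intermediate
3 | (Z)-3-iodo-2-methylprop-2-en-1-ol | I/C=C(/C)CO | intermediate
4 | tert-butyl{[(2Z)-3-iodo-2-methylprop-2-en-1-yl]oxy}dimethylsilane | I/C=C(/C)CO[Si](C)(C)C(C)(C)C | intermediate
5 | tert-butyl(dimethyl){[(2Z)-2-methylpenta-2,4-dien-1-yl]oxy}silane | C=C/C=C(/C)CO[Si](C)(C)C(C)(C)C | intermediate
6 | methyl pent-4-enoate | COC(=O)CCC=C | starting material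
7 | lithium 1-methoxypenta-1,4-dien-1-olate | [Li+].COC([O-])=CCC=C | intermediate
8 | methyl 2-bromopent-4-enoate (racemic) | COC(=O)C(Br)CC=C | intermediate
9 | 2-bromopent-4-en-1-ol (racemic) | OCC(Br)CC=C | intermediate
10 | 2-bromopent-4-en-1-yl benzyl(phenyl)carbamate (racemic) | O=C(OCC(Br)CC=C)N(Cc1ccccc1)c1ccccc1 | intermediate
11 | 2-bromopent-4-en-1-yl acetate (racemic) | CC(=O)OCC(Br)CC=C | intermediate
12 | 9-[(3Z)-5-{[tert-butyl(dimethyl)silyl]oxy}-4-methylpent-3-en-1-yl]-9-borabicyclo[3.3.1]nonane | CC(C)(C)[Si](C)(C)OC/C(C)=C\CCB1C2CCCC1CCC2 | intermediate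
13 | (2S,5Z)-7-{[tert-butyl(dimethyl)silyl]oxy}-6-methyl-2-(prop-2-en-1-yl)hept-5-en-1-yl benzyl(phenyl)carbamate | C=CC[C@H](CC/C=C(/C)CO[Si](C)(C)C(C)(C)C)COC(=O)N(Cc1ccccc1)c1ccccc1 | intermediate
14 | (2S,5Z)-7-{[tert-butyl(dimethyl)silyl]oxy}-6-methyl-2-(prop-2-en-1-yl)hept-5-en-1-ol | C=CC[C@H](CC/C=C(/C)CO[Si](C)(C)C(C)(C)C)CO | intermediate
15 | (2S,5Z)-7-{[tert-butyl(dimethyl)silyl]oxy}-6-methyl-2-(prop-2-en-1-yl)hept-5-en-1-yl acetate | C=CC[C@H](CC/C=C(/C)CO[Si](C)(C)C(C)(C)C)COC(C)=O | intermediate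
16 | (2R,5Z)-2-[3-(9-borabicyclo[3.3.1]nonan-9-yl)propyl]-7-{[tert-butyl(dimethyl)silyl]oxy}-6-methylhept-5-en-1-yl acetate | CC(=O)OC[C@@H](CC/C=C(/C)CO[Si](C)(C)C(C)(C)C)CCCB1C2CCCC1CCC2 | intermediate
17 | (2R,6R,9Z)-6-[(acetyloxy)methyl]-11-{[tert-butyl(dimethyl)silyl]oxy}-10-methyl-2-(prop-2-en-1-yl)undec-9-en-1-yl acetate | CC(=O)OC[C@@H](CC=C)CCC[C@H](CC/C=C(/C)CO[Si](C)(C)C(C)(C)C)COC(C)=O | intermediate
18 | furan-2(5H)-one | O=C1OCC=C1 | starting material
19 | trans-3,4-dibromooxolan-2-one (racemic, one enantiomer drawn) | O=C1OC[C@@H](Br)[C@@H]1Br | intermediate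
20 | 3-bromofuran-2(5H)-one | O=C1OCC=C1Br | intermediate
21 | (2S,6R,9Z)-6-[(acetyloxy)methyl]-2-[3-(9-borabicyclo[3.3.1]nonan-9-yl)propyl]-11-{[tert-butyl(dimethyl)silyl]oxy}-10-methylundec-9-en-1-yl acetate | CC(=O)OC[C@@H](CCCB1C2CCCC1CCC2)CCC[C@H](CC/C=C(/C)CO[Si](C)(C)C(C)(C)C)COC(C)=O | intermediate
22 | (2R,6R,9Z)-6-[(acetyloxy)methyl]-11-{[tert-butyl(dimethyl)silyl]oxy}-10-methyl-2-[3-(2-oxo-2,5-dihydrofuran-3-yl)propyl]undec-9-en-1-yl acetate | CC(=O)OC[C@@H](CCCC1=CCOC1=O)CCC[C@H](CC/C=C(/C)CO[Si](C)(C)C(C)(C)C)COC(C)=O | intermediate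
23 | (2R,6R,9Z)-6-[(acetyloxy)methyl]-11-hydroxy-10-methyl-2-[3-(2-oxo-2,5-dihydrofuran-3-yl)propyl]undec-9-en-1-yl acetate | CC(=O)OC[C@@H](CCCC1=CCOC1=O)CCC[C@H](CC/C=C(/C)CO)COC(C)=O | target

**Step count**

Total step count: 14.
Longest linear sequence: 9 steps (1, 2, 3, 8, 9, 10, 11, 13, 14; the branch from 6 through steps 4, 5, 6 is equally long).

**Steps most likely to fail, with fallbacks**

Step 11 (the new coupling). The acetate is a weaker donor than the carbamate, so enantiocontrol at C2 may be low. Residual alkoxide may transesterify the acetates. The homoallylic radical from 11 may leak through a 1,2-vinyl shift. The fallback uses only the established carbamate-directed coupling; it sets out from carbamate 13 (with racemic bromide 10) and comes back to the route at 17, so steps 9 and 10 fall away. Carbamate 13 is hydroborated with 9-BBN-H to (2R,5Z)-2-[3-(9-borabicyclo[3.3.1]nonan-9-yl)propyl]-7-{[tert-butyl(dimethyl)silyl]oxy}-6-methylhept-5-en-1-yl benzyl(phenyl)carbamate F1. This is coupled with 10 under the conditions of step 8 but with the enantiomer of the ligand that sets the new centre as R, giving (2R,6R,9Z)-6-({[benzyl(phenyl)carbamoyl]oxy}methyl)-11-{[tert-butyl(dimethyl)silyl]oxy}-10-methyl-2-(prop-2-en-1-yl)undec-9-en-1-yl benzyl(phenyl)carbamate F2. LiAlH4 (THF, 0 °C to rt) cleaves both carbamates to (2R,6R,9Z)-11-{[tert-butyl(dimethyl)silyl]oxy}-6-(hydroxymethyl)-10-methyl-2-(prop-2-en-1-yl)undec-9-en-1-ol F3, and Ac2O/pyridine/DMAP acetylates both primary alcohols to give 17.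

Step 8. Monohydroboration of the conjugated diene may not be fully regioselective. The homoallyl–nickel species may lose a β-hydride. The homoallylic bromide 10 is a more demanding electrophile than those on which the coupling is established. The fallback sets the same stereocentre by auxiliary-controlled enolate alkylation; it sets out from iodide 4 and comes back at alcohol 14. Methyl but-3-enoate is hydroborated with 9-BBN-H to methyl 4-(9-borabicyclo[3.3.1]nonan-9-yl)butanoate F4 and coupled with 4 (PdCl2(dppf), AsPh3, Cs2CO3, DMF/THF/H2O, rt, retention of the Z geometry) to methyl (5Z)-7-{[tert-butyl(dimethyl)silyl]oxy}-6-methylhept-5-enoate F5. LiOH (THF/H2O) gives (5Z)-7-{[tert-butyl(dimethyl)silyl]oxy}-6-methylhept-5-enoic acid F6. Pivaloyl chloride/Et3N converts it into (5Z)-7-{[tert-butyl(dimethyl)silyl]oxy}-6-methylhept-5-enoic 2,2-dimethylpropanoic anhydride F7, which acylates lithiated (R)-4-benzyl-1,3-oxazolidin-2-one (n-BuLi, THF, −78 °C) to (4R)-4-benzyl-3-[(5Z)-7-{[tert-butyl(dimethyl)silyl]oxy}-6-methylhept-5-enoyl]-1,3-oxazolidin-2-one F8. NaN(SiMe3)2 (THF, −78 °C) gives the chelated enolate sodium (1Z,5Z)-1-[(4R)-4-benzyl-2-oxo-1,3-oxazolidin-3-yl]-7-{[tert-butyl(dimethyl)silyl]oxy}-6-methylhepta-1,5-dien-1-olate F9. Allyl iodide alkylates it on the face away from the benzyl group (Evans alkylation) to (4R)-4-benzyl-3-[(2S,5Z)-7-{[tert-butyl(dimethyl)silyl]oxy}-6-methyl-2-(prop-2-en-1-yl)hept-5-enoyl]-1,3-oxazolidin-2-one F10. LiBH4 (Et2O, H2O, 0 °C) releases the auxiliary and gives 14.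

Step 13. The bromobutenolide 20 is sensitive to aqueous base and may decompose faster than it couples, and the borane may protodeboronate. The fallback builds the butenolide ring on the terminal olefin instead of coupling a preformed ring; it sets out from diacetate 17 and comes back at 22. Diacetate 17 and methyl 4-hydroxybut-2-ynoate are joined with CpRu(cod)Cl (5 mol %) in MeOH at reflux (ruthenium-catalysed Alder-ene-type alkene–alkyne addition, which engages only the terminal olefin and forms the C–C bond α to the ester). This gives methyl (2Z)-2-[(2E,4R,8R,11Z)-4,8-bis[(acetyloxy)methyl]-13-{[tert-butyl(dimethyl)silyl]oxy}-12-methyltrideca-2,11-dien-1-yl]-4-hydroxybut-2-enoate F11, which lactonises in the flask to (2R,6R,9Z)-6-[(acetyloxy)methyl]-11-{[tert-butyl(dimethyl)silyl]oxy}-10-methyl-2-[(1E)-3-(2-oxo-2,5-dihydrofuran-3-yl)prop-1-en-1-yl]undec-9-en-1-yl acetate F12. Hydrogenation with RhCl(PPh3)3/H2 (benzene, rt) saturates only the disubstituted olefin and gives 22.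

Further compounds
F1 | step 11 | (2R,5Z)-2-[3-(9-borabicyclo[3.3.1]nonan-9-yl)propyl]-7-{[tert-butyl(dimethyl)silyl]oxy}-6-methylhept-5-en-1-yl benzyl(phenyl)carbamate | O=C(OC[C@@H](CC/C=C(/C)CO[Si](C)(C)C(C)(C)C)CCCB1C2CCCC1CCC2)N(Cc1ccccc1)c1ccccc1
F2 | step 11 | (2R,6R,9Z)-6-({[benzyl(phenyl)carbamoyl]oxy}methyl)-11-{[tert-butyl(dimethyl)silyl]oxy}-10-methyl-2-(prop-2-en-1-yl)undec-9-en-1-yl benzyl(phenyl)carbamate | O=C(OC[C@@H](CC=C)CCC[C@H](CC/C=C(/C)CO[Si](C)(C)C(C)(C)C)COC(=O)N(Cc1ccccc1)c1ccccc1)N(Cc1ccccc1)c1ccccc1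
F3 | step 11 | (2R,6R,9Z)-11-{[tert-butyl(dimethyl)silyl]oxy}-6-(hydroxymethyl)-10-methyl-2-(prop-2-en-1-yl)undec-9-en-1-ol | OC[C@@H](CC=C)CCC[C@H](CC/C=C(/C)CO[Si](C)(C)C(C)(C)C)CO
F4 | step 8 | methyl 4-(9-borabicyclo[3.3.1]nonan-9-yl)butanoate | COC(=O)CCCB1C2CCCC1CCC2
F5 | step 8 | methyl (5Z)-7-{[tert-butyl(dimethyl)silyl]oxy}-6-methylhept-5-enoate | COC(=O)CCC/C=C(/C)CO[Si](C)(C)C(C)(C)C
F6 | step 8 | (5Z)-7-{[tert-butyl(dimethyl)silyl]oxy}-6-methylhept-5-enoic acid | OC(=O)CCC/C=C(/C)CO[Si](C)(C)C(C)(C)C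
F7 | step 8 | (5Z)-7-{[tert-butyl(dimethyl)silyl]oxy}-6-methylhept-5-enoic 2,2-dimethylpropanoic anhydride | CC(C)(C)C(=O)OC(=O)CCC/C=C(/C)CO[Si](C)(C)C(C)(C)C
F8 | step 8 | (4R)-4-benzyl-3-[(5Z)-7-{[tert-butyl(dimethyl)silyl]oxy}-6-methylhept-5-enoyl]-1,3-oxazolidin-2-one | O=C(CCC/C=C(/C)CO[Si](C)(C)C(C)(C)C)N1[C@H](Cc2ccccc2)COC1=O
F9 | step 8 | sodium (1Z,5Z)-1-[(4R)-4-benzyl-2-oxo-1,3-oxazolidin-3-yl]-7-{[tert-butyl(dimethyl)silyl]oxy}-6-methylhepta-1,5-dien-1-olate | [Na+].[O-]/C(=C\CC/C=C(/C)CO[Si](C)(C)C(C)(C)C)N1[C@H](Cc2ccccc2)COC1=O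
F10 | step 8 | (4R)-4-benzyl-3-[(2S,5Z)-7-{[tert-butyl(dimethyl)silyl]oxy}-6-methyl-2-(prop-2-en-1-yl)hept-5-enoyl]-1,3-oxazolidin-2-one | O=C([C@H](CC=C)CC/C=C(/C)CO[Si](C)(C)C(C)(C)C)N1[C@H](Cc2ccccc2)COC1=O
F11 | step 13 | methyl (2Z)-2-[(2E,4R,8R,11Z)-4,8-bis[(acetyloxy)methyl]-13-{[tert-butyl(dimethyl)silyl]oxy}-12-methyltrideca-2,11-dien-1-yl]-4-hydroxybut-2-enoate | CC(=O)OC[C@@H](/C=C/C/C(C(=O)OC)=C/CO)CCC[C@H](CC/C=C(/C)CO[Si](C)(C)C(C)(C)C)COC(C)=O
F12 | step 13 | (2R,6R,9Z)-6-[(acetyloxy)methyl]-11-{[tert-butyl(dimethyl)silyl]oxy}-10-methyl-2-[(1E)-3-(2-oxo-2,5-dihydrofuran-3-yl)prop-1-en-1-yl]undec-9-en-1-yl acetate | CC(=O)OC[C@@H](/C=C/CC1=CCOC1=O)CCC[C@H](CC/C=C(/C)CO[Si](C)(C)C(C)(C)C)COC(C)=O
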